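C3 of the catechol flavanone is bonded to three carbon groups: the C4 carbonyl on ring A, C8'' of the naringenin unit and C2 carrying ring B. C3 is therefore introduced as a carbene carbon. A rhodium carbene from an aryl diazomethyl ketone is attacked by C8'' of protected (2S)-naringenin, and the enol so formed is trapped by a protected 3,4-dihydroxybenzaldehyde under a chiral phosphoric acid. C3–C8'', C2–C3 and both stereocentres arise in one operation, and no ring is closed. The precursor is a 2-diazo-1-arylethanone with both ortho oxygens silylated. Desilylation, Mitsunobu closure of O1–C2 with inversion and hydrogenolysis complete the synthesis.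

Key step: step 7

Remark on notation and assumption: locants without primes belong to the catechol flavanone (unit 1, rings A and B), doubly primed locants to the naringenin unit (unit 2), triply primed ones to its 4-hydroxyphenyl ring. TBS = tert-butyldimethylsilyl. (R)-TRIP = (R)-3,3'-bis(2,4,6-triisopropylphenyl)-1,1'-binaphthalene-2,2'-diyl hydrogen phosphate. It is assumed that the sense of induction can be matched to the target by the choice of enantiomer of this acid.

Design choices for the three components: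
- **Naringenin partner:** O7'' and O4''' are benzylated without carbonate base, which would open the flavanone through the 4'''-phenoxide and racemise C2''. O5'' carries a TBS group, which removes the last O–H bond and screens C6''.
- **Aldehyde:** the catechol is protected as two benzyl carbonates. This makes the aldehyde more electrophilic and the later carbinol less prone to ionise, and the groups leave in the final hydrogenolysis.
- **Diazoketone:** it is made from the methyl ketone by diazo transfer, so no hindered acid chloride is needed.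

Step 1
Reactants: 1 (2S)-naringenin
Product: 2 (2S)-7-(benzyloxy)-2-[4-(benzyloxy)phenyl]-5-hydroxychroman-4-one
Conditions: BnOH (2.4 equiv), PPh3, DIAD, THF, 0 °C to rt
Reagents that add atoms: benzyl alcohol, OCc1ccccc1
Why: Mitsunobu etherification alkylates the two non-chelated phenols (7''-OH and 4'''-OH) and leaves the hydrogen-bonded 5''-OH, under conditions free of the carbonate bases that would open the ring and erode the 2''S centre.

Step 2
Reactants: 2 (2S)-7-(benzyloxy)-2-[4-(benzyloxy)phenyl]-5-hydroxychroman-4-one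
Product: 3 (2S)-7-(benzyloxy)-2-[4-(benzyloxy)phenyl]-5-(tert-butyldimethylsilyloxy)chroman-4-one
Conditions: TBSOTf, 2,6-lutidine, CH2Cl2, 0 °C
Reagents that add atoms: tert-butyldimethylsilyl trifluoromethanesulfonate, CC(C)(C)[Si](C)(C)OS(=O)(=O)C(F)(F)F
Why: Silyl ether formation with the reactive silyl triflate and a hindered pyridine base caps the chelated phenol, so that no O–H bond is left for carbene insertion and C6'' sits between two bulky groups.

Step 3
Reactants: 4 3,4-dihydroxybenzaldehyde
Product: 5 dibenzyl (4-formyl-1,2-phenylene) biscarbonate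
Conditions: benzyl chloroformate (2.3 equiv), Et3N, CH2Cl2, 0 °C
Reagents that add atoms: benzyl chloroformate, O=C(Cl)OCc1ccccc1
Why: Acylation of both phenols by the chloroformate (carbonate formation) is routine and gives an electron-poor aldehyde whose protecting groups are cleaved by hydrogenolysis.

Step 4
Reactants: 6 2,4,6-trihydroxyacetophenone
Product: 7 1-[4-(benzyloxy)-2,6-dihydroxyphenyl]ethanone
Conditions: BnBr (1.0 equiv), K2CO3 (1.0 equiv), DMF, 0 °C to rt
Reagents that add atoms: benzyl bromide, BrCc1ccccc1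
Why: Williamson etherification with one equivalent of base and halide should occur at the 4-OH, the most acidic and sterically open phenol of the acylphloroglucinol.

Step 5
Reactants: 7 1-[4-(benzyloxy)-2,6-dihydroxyphenyl]ethanone
Product: 8 1-[4-(benzyloxy)-2,6-bis(tert-butyldimethylsilyloxy)phenyl]ethanone
Conditions: TBSCl, imidazole, DMF, rt
Reagents that add atoms: tert-butyldimethylsilyl chloride, CC(C)(C)[Si](C)(C)Cl
Why: Standard silyl ether formation caps both ortho phenols with groups that offer no C–H bond within reach of the later carbene and that fluoride removes under nearly neutral conditions.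

Step 6
Reactants: 8 1-[4-(benzyloxy)-2,6-bis(tert-butyldimethylsilyloxy)phenyl]ethanone
Product: 10 2-diazo-1-[4-(benzyloxy)-2,6-bis(tert-butyldimethylsilyloxy)phenyl]ethanone, via trifluoroacetyl ketone 9 (not isolated)
Conditions: LiN(SiMe3)2, THF, −78 °C; CF3CO2CH2CF3, −78 °C; then MsN3, Et3N, H2O (1 equiv), MeCN, rt
Reagents that add atoms: methanesulfonyl azide, CS(=O)(=O)N=[N+]=[N-]; 2,2,2-trifluoroethyl trifluoroacetate, O=C(OCC(F)(F)F)C(F)(F)F (its atoms stay only in 9)
Why: Detrifluoroacetylative diazo transfer (a Regitz-type diazo transfer onto an activated ketone): the kinetic lithium enolate is trifluoroacetylated at low temperature, and the 1,3-dicarbonyl compound 9 then accepts the diazo group and passes its trifluoroacetyl group to the sulfonamide.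

Step 7
Reactants: 10 2-diazo-1-[4-(benzyloxy)-2,6-bis(tert-butyldimethylsilyloxy)phenyl]ethanone; 3 (2S)-7-(benzyloxy)-2-[4-(benzyloxy)phenyl]-5-(tert-butyldimethylsilyloxy)chroman-4-one; 5 dibenzyl (4-formyl-1,2-phenylene) biscarbonate
Product: 12 anti aldol (2R,3S)-1-[4-(benzyloxy)-2,6-bis(tert-butyldimethylsilyloxy)phenyl]-3-{3,4-bis[(benzyloxycarbonyl)oxy]phenyl}-2-{(2S)-7-(benzyloxy)-2-[4-(benzyloxy)phenyl]-5-(tert-butyldimethylsilyloxy)-4-oxochroman-8-yl}-3-hydroxypropan-1-one, via Z-enol 11 (not isolated)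
Conditions: Rh2(OAc)4 (2 mol %), (R)-TRIP (10 mol %), 4 Å MS, CH2Cl2, −10 °C, 10 added over 4 h
Reagents that add atoms: none
Why: Proposed new method: Rh2(OAc)4 turns 10 into an electrophilic acceptor carbene, C8'' of the acylphloroglucinol ring of 3 attacks it in a Friedel–Crafts sense, and loss of the ring proton from the zwitterion leaves the Z-enol 11. Before 11 tautomerises to the ketone, it adds to aldehyde 5, which is held and activated by the phosphoric acid, and this forms C2–C3. The closest known reaction type is the three-component coupling of diazo compounds, electron-rich arenes and imines under Rh2(OAc)4 and a chiral phosphoric acid, which traps the zwitterionic intermediate; an acceptor-only diazoketone, an alkoxyarene and an aldehyde have not been joined in this way. No ring is closed; both stereocentres arise in the aldol event, where the acid bridges the enol O–H and the aldehyde C=O so that its aryl pocket selects the enol face (3R) and the aldehyde face (S carbinol), and the Z-enol with its two aryl groups trans is expected to react through an open arrangement that keeps the ring B aryl away from the C8'' aryl group, which gives the anti isomer. Attack at C8'' and not at C6'' is secured by the substrate, because C6'' lies between the OTBS and OBn groups while C8'' is flanked only by OBn and the ring oxygen. Chemoselectivity rests on the silyl ethers ortho to the acyl group (no C–H bond in insertion range, weakly basic oxygen), on the absence of any O–H bond, on an aldehyde that is a good electrophile but a poor donor toward the carbene, and on slow addition of 10 against carbene dimerisation.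

Step 8
Reactants: 12 anti aldol (2R,3S)-1-[4-(benzyloxy)-2,6-bis(tert-butyldimethylsilyloxy)phenyl]-3-{3,4-bis[(benzyloxycarbonyl)oxy]phenyl}-2-{(2S)-7-(benzyloxy)-2-[4-(benzyloxy)phenyl]-5-(tert-butyldimethylsilyloxy)-4-oxochroman-8-yl}-3-hydroxypropan-1-one
Product: 13 (2R,3S)-1-[4-(benzyloxy)-2,6-dihydroxyphenyl]-3-{3,4-bis[(benzyloxycarbonyl)oxy]phenyl}-2-{(2S)-7-(benzyloxy)-2-[4-(benzyloxy)phenyl]-5-hydroxy-4-oxochroman-8-yl}-3-hydroxypropan-1-one
Conditions: HF·pyridine, pyridine, THF, 0 °C to rt
Reagents that add atoms: none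
Why: Fluoride-mediated cleavage of the three aryl silyl ethers under buffered, mildly acidic conditions should spare the benzyl ethers and carbonates and avoid the retro-aldol cleavage or C3 epimerisation that a basic fluoride source could cause.

Step 9
Reactants: 13 (2R,3S)-1-[4-(benzyloxy)-2,6-dihydroxyphenyl]-3-{3,4-bis[(benzyloxycarbonyl)oxy]phenyl}-2-{(2S)-7-(benzyloxy)-2-[4-(benzyloxy)phenyl]-5-hydroxy-4-oxochroman-8-yl}-3-hydroxypropan-1-one
Product: 14 (2S)-7-(benzyloxy)-2-[4-(benzyloxy)phenyl]-8-{(2R,3R)-7-(benzyloxy)-2-{3,4-bis[(benzyloxycarbonyl)oxy]phenyl}-5-hydroxy-4-oxochroman-3-yl}-5-hydroxychroman-4-one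
Conditions: PPh3, DIAD, THF (0.01 M), 0 °C
Reagents that add atoms: none
Why: Intramolecular Mitsunobu etherification: an ortho phenol of ring A displaces the phosphonium-activated benzylic oxygen in a 6-exo-tet SN2 step with inversion (S carbinol to 2R), so the anti aldol gives the 2,3-cis flavanone with C3 untouched, and the carbonate-bearing aryl group disfavours ionisation at C2.

Step 10
Reactants: 14 (2S)-7-(benzyloxy)-2-[4-(benzyloxy)phenyl]-8-{(2R,3R)-7-(benzyloxy)-2-{3,4-bis[(benzyloxycarbonyl)oxy]phenyl}-5-hydroxy-4-oxochroman-3-yl}-5-hydroxychroman-4-one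
Product: 15 (2S)-8-[(2R,3R)-2-(3,4-dihydroxyphenyl)-5,7-dihydroxy-4-oxochroman-3-yl]-5,7-dihydroxy-2-(4-hydroxyphenyl)chroman-4-one (CNP0105436.1)
Conditions: H2 (1 atm), Pd/C, EtOAc–MeOH, rt
Reagents that add atoms: none
Why: Catalytic hydrogenolysis should cleave the three benzyl ethers and the two benzyl carbonates (the latter with loss of CO2) under neutral conditions that leave the epimerisable cis C2/C3 pair and C2'' alone.

Compound list
1 | (2S)-naringenin | O=C1C[C@@H](c2ccc(O)cc2)Oc2cc(O)cc(O)c12 | starting material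
2 | (2S)-7-(benzyloxy)-2-[4-(benzyloxy)phenyl]-5-hydroxychroman-4-one | O=C1C[C@@H](c2ccc(OCc3ccccc3)cc2)Oc2cc(OCc3ccccc3)cc(O)c12 | intermediate
3 | (2S)-7-(benzyloxy)-2-[4-(benzyloxy)phenyl]-5-(tert-butyldimethylsilyloxy)chroman-4-one | O=C1C[C@@H](c2ccc(OCc3ccccc3)cc2)Oc2cc(OCc3ccccc3)cc(O[Si](C)(C)C(C)(C)C)c12 | intermediate
4 | 3,4-dihydroxybenzaldehyde | O=Cc1ccc(O)c(O)c1 | starting material
5 | dibenzyl (4-formyl-1,2-phenylene) biscarbonate | O=Cc1ccc(OC(=O)OCc2ccccc2)c(OC(=O)OCc2ccccc2)c1 | intermediate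
6 | 2,4,6-trihydroxyacetophenone | CC(=O)c1c(O)cc(O)cc1O | starting material
7 | 1-[4-(benzyloxy)-2,6-dihydroxyphenyl]ethanone | CC(=O)c1c(O)cc(OCc2ccccc2)cc1O | intermediate
8 | 1-[4-(benzyloxy)-2,6-bis(tert-butyldimethylsilyloxy)phenyl]ethanone | CC(=O)c1c(O[Si](C)(C)C(C)(C)C)cc(OCc2ccccc2)cc1O[Si](C)(C)C(C)(C)C | intermediate
9 | 1-[4-(benzyloxy)-2,6-bis(tert-butyldimethylsilyloxy)phenyl]-4,4,4-trifluorobutane-1,3-dione (trifluoroacetyl ketone, not isolated) | O=C(CC(=O)C(F)(F)F)c1c(O[Si](C)(C)C(C)(C)C)cc(OCc2ccccc2)cc1O[Si](C)(C)C(C)(C)C | intermediate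
10 | 2-diazo-1-[4-(benzyloxy)-2,6-bis(tert-butyldimethylsilyloxy)phenyl]ethanone | [N-]=[N+]=CC(=O)c1c(O[Si](C)(C)C(C)(C)C)cc(OCc2ccccc2)cc1O[Si](C)(C)C(C)(C)C | intermediate
11 | (Z)-1-[4-(benzyloxy)-2,6-bis(tert-butyldimethylsilyloxy)phenyl]-2-{(2S)-7-(benzyloxy)-2-[4-(benzyloxy)phenyl]-5-(tert-butyldimethylsilyloxy)-4-oxochroman-8-yl}ethen-1-ol (Z-enol, not isolated) | O=C1C[C@@H](c2ccc(OCc3ccccc3)cc2)Oc2c1c(O[Si](C)(C)C(C)(C)C)cc(OCc1ccccc1)c2/C=C(\O)c1c(O[Si](C)(C)C(C)(C)C)cc(OCc2ccccc2)cc1O[Si](C)(C)C(C)(C)C | intermediate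
12 | (2R,3S)-1-[4-(benzyloxy)-2,6-bis(tert-butyldimethylsilyloxy)phenyl]-3-{3,4-bis[(benzyloxycarbonyl)oxy]phenyl}-2-{(2S)-7-(benzyloxy)-2-[4-(benzyloxy)phenyl]-5-(tert-butyldimethylsilyloxy)-4-oxochroman-8-yl}-3-hydroxypropan-1-one (anti aldol; 3R and S carbinol in flavanone numbering) | O=C1C[C@@H](c2ccc(OCc3ccccc3)cc2)Oc2c1c(O[Si](C)(C)C(C)(C)C)cc(OCc1ccccc1)c2[C@H]([C@H](O)c1ccc(OC(=O)OCc2ccccc2)c(OC(=O)OCc2ccccc2)c1)C(=O)c1c(O[Si](C)(C)C(C)(C)C)cc(OCc2ccccc2)cc1O[Si](C)(C)C(C)(C)C | intermediate
13 | (2R,3S)-1-[4-(benzyloxy)-2,6-dihydroxyphenyl]-3-{3,4-bis[(benzyloxycarbonyl)oxy]phenyl}-2-{(2S)-7-(benzyloxy)-2-[4-(benzyloxy)phenyl]-5-hydroxy-4-oxochroman-8-yl}-3-hydroxypropan-1-one | O=C1C[C@@H](c2ccc(OCc3ccccc3)cc2)Oc2c1c(O)cc(OCc1ccccc1)c2[C@H]([C@H](O)c1ccc(OC(=O)OCc2ccccc2)c(OC(=O)OCc2ccccc2)c1)C(=O)c1c(O)cc(OCc2ccccc2)cc1O | intermediate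
14 | (2S)-7-(benzyloxy)-2-[4-(benzyloxy)phenyl]-8-{(2R,3R)-7-(benzyloxy)-2-{3,4-bis[(benzyloxycarbonyl)oxy]phenyl}-5-hydroxy-4-oxochroman-3-yl}-5-hydroxychroman-4-one (2,3-cis) | O=C1C[C@@H](c2ccc(OCc3ccccc3)cc2)Oc2c1c(O)cc(OCc1ccccc1)c2[C@H]1C(=O)c2c(O)cc(OCc3ccccc3)cc2O[C@H]1c1ccc(OC(=O)OCc2ccccc2)c(OC(=O)OCc2ccccc2)c1 | intermediate
15 | (2S)-8-[(2R,3R)-2-(3,4-dihydroxyphenyl)-5,7-dihydroxy-4-oxochroman-3-yl]-5,7-dihydroxy-2-(4-hydroxyphenyl)chroman-4-one (CNP0105436.1) | O=C1C[C@@H](c2ccc(O)cc2)Oc2c1c(O)cc(O)c2[C@H]1C(=O)c2c(O)cc(O)cc2O[C@H]1c1ccc(O)c(O)c1 | target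

Total step count: 10.
Longest linear sequence: 7 steps (steps 4, 5, 6, 7, 8, 9 and 10, from 2,4,6-trihydroxyacetophenone 6).

Steps most likely to fail

1. Step 7 (Proposed new method). Several processes could defeat it:
- tautomerisation of enol 11 could outrun its capture by the aldehyde;
- the arene could attack through C6'' or not at all, so that the carbene dimerises or is taken up by a silyloxy oxygen of its own ring;
- the acid could give poor facial or anti/syn control.

The fallback uses known chemistry, sets out from 3 and 8 and comes back at 12. Electrophilic iodination of 3 (I2, AgOCOCF3, CH2Cl2, 0 °C) should enter the less hindered C8'' and give (2S)-7-(benzyloxy)-2-[4-(benzyloxy)phenyl]-5-(tert-butyldimethylsilyloxy)-8-iodochroman-4-one F1. Soft enolisation of ketone 8 (TMSOTf, Et3N, CH2Cl2, 0 °C) gives the trimethylsilyl enol ether F2. Palladium-catalysed arylation of the tin enolate made in the flask from F2 (Pd(OAc)2, P(t-Bu)3, Bu3SnF, toluene, 85 °C) with F1 joins C3 to C8'' and gives the deoxybenzoin F3, the ketone that tautomerisation of 11 would also give. F3 is then converted into its dicyclohexylboron enolate (Cy2BCl, Et3N, Et2O, 0 °C) and added to aldehyde 5 at −78 °C in an anti-selective boron aldol reaction. The two anti isomers are diastereomers because of the fixed 2''S centre, and chromatography should separate them and deliver 12. A chiral dialkylboron halide could add reagent control.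

2. Step 9. The activated carbinol may lose its configuration by β-elimination toward the α-aryl enone or by ionisation at C2, and the basic betaine may epimerise C3 toward the trans isomer. The fallback replaces the redox condensation by a sulfonate displacement, sets out from 12 and comes back at 14. The carbinol of 12 is mesylated with retention while the phenols are still silylated (Ms2O, pyridine, CH2Cl2, −20 °C), giving the mesylate F4. Buffered fluoride (Bu4NF, AcOH, THF, 0 °C) then removes the three silyl groups, and the ortho phenoxide released beside the ketone displaces the mesylate in a 6-exo-tet SN2 step with inversion, which gives 14 directly.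

3. Step 6. In the lithium enolate of 8 a silyl group may migrate from an ortho oxygen to the enolate oxygen, or silyl groups may be lost under the basic conditions. The fallback avoids any metal enolate, sets out from 8 and comes back at 10. Condensation of 8 with tert-butoxybis(dimethylamino)methane (toluene, 60 °C) gives the enaminone F5. Diazo transfer from methanesulfonyl azide (MeCN, rt) proceeds by cycloaddition to the enamine double bond and fragmentation, releasing the formamidine and leaving 10.

Further compounds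
F1 | step 7 | (2S)-7-(benzyloxy)-2-[4-(benzyloxy)phenyl]-5-(tert-butyldimethylsilyloxy)-8-iodochroman-4-one | O=C1C[C@@H](c2ccc(OCc3ccccc3)cc2)Oc2c(I)c(OCc3ccccc3)cc(O[Si](C)(C)C(C)(C)C)c12
F2 | step 7 | {1-[4-(benzyloxy)-2,6-bis(tert-butyldimethylsilyloxy)phenyl]ethenyloxy}trimethylsilane | C=C(O[Si](C)(C)C)c1c(O[Si](C)(C)C(C)(C)C)cc(OCc2ccccc2)cc1O[Si](C)(C)C(C)(C)C
F3 | step 7 | 1-[4-(benzyloxy)-2,6-bis(tert-butyldimethylsilyloxy)phenyl]-2-{(2S)-7-(benzyloxy)-2-[4-(benzyloxy)phenyl]-5-(tert-butyldimethylsilyloxy)-4-oxochroman-8-yl}ethanone | O=C1C[C@@H](c2ccc(OCc3ccccc3)cc2)Oc2c(CC(=O)c3c(O[Si](C)(C)C(C)(C)C)cc(OCc4ccccc4)cc3O[Si](C)(C)C(C)(C)C)c(OCc3ccccc3)cc(O[Si](C)(C)C(C)(C)C)c12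
F4 | step 9 | (1S,2R)-3-[4-(benzyloxy)-2,6-bis(tert-butyldimethylsilyloxy)phenyl]-1-{3,4-bis[(benzyloxycarbonyl)oxy]phenyl}-2-{(2S)-7-(benzyloxy)-2-[4-(benzyloxy)phenyl]-5-(tert-butyldimethylsilyloxy)-4-oxochroman-8-yl}-3-oxopropyl methanesulfonate | O=C1C[C@@H](c2ccc(OCc3ccccc3)cc2)Oc2c1c(O[Si](C)(C)C(C)(C)C)cc(OCc1ccccc1)c2[C@H]([C@H](OS(C)(=O)=O)c1ccc(OC(=O)OCc2ccccc2)c(OC(=O)OCc2ccccc2)c1)C(=O)c1c(O[Si](C)(C)C(C)(C)C)cc(OCc2ccccc2)cc1O[Si](C)(C)C(C)(C)C
F5 | step 6 | (E)-1-[4-(benzyloxy)-2,6-bis(tert-butyldimethylsilyloxy)phenyl]-3-(dimethylamino)prop-2-en-1-one | CN(C)/C=C/C(=O)c1c(O[Si](C)(C)C(C)(C)C)cc(OCc2ccccc2)cc1O[Si](C)(C)C(C)(C)C
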